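3 questions ranked these flasks for me; in each, incoming ligand replaces one position on the starting complex, then a second on the complex with one exchanged, and the score is the share of complex with one exchanged in the two products together.

| flask | starting complex | incoming ligand | scavenger | protic impurity | temperature | remark | time |
|---|---|---|---|---|---|---|---|
| Monday's | 0.020 M | 0.022 M | 0.030 M | 6 mM | −35 °C | run made earlier |  |
| Thursday's | 0.020 M | 0.031 M | 0.030 M | 6 mM | −20 °C | run made earlier |  |
| Tuesday's | 0.020 M | 0.048 M | 0.030 M | 6 mM | −35 °C | run made earlier |  |
| alder | 0.020 M (in portions, 2, over 80 s) | 0.0220 M | 0.0300 M | 6.00 mM | −20 °C | first portion at the start, last at 80 s | 3.0 min |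
| cedar | 0.020 M (fed, over 80 s) | 0.0220 M | 0.0300 M | 6.00 mM | −20 °C | all else is in the flask from the start; the feed brings no volume worth counting | 3.0 min |
| oak | 0.020 M | 0.0220 M (fed, over 80 s) | 0.0300 M | 6.00 mM |  | the addition at −50 °C, then warmed to −20 °C; the feed brings no volume worth counting | 3.0 min |
| maple | 0.020 M | 0.0220 M (fed, over 80 s) | 0.0300 M | 6.00 mM | −20 °C | all else is in the flask from the start; the feed brings no volume worth counting | 3.0 min |

| run | time / min | complex with one exchanged / % | complex with two exchanged / % | starting complex / % |
|---|---|---|---|---|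
| Monday's | 0.667 | 34 | 4 | 61 |
| Monday's | 1.33 | 41 | 7 | 42 |
| Monday's | 2.00 | 49 | 10 | 34 |
| Monday's | 3.00 | 52 | 15 | 23 |
| Monday's | 4.00 | 50 | 21 | 23 |
| Thursday's | 0.200 | 37 | 9 | 49 |
| Thursday's | 0.667 | 46 | 28 | 26 |
| Thursday's | 1.00 | 42 | 33 | 16 |
| Thursday's | 1.50 | 39 | 40 | 11 |
| Thursday's | 2.50 | 34 | 51 | 6 |
| Tuesday's | 0.417 | 42 | 8 | 45 |
| Tuesday's | 0.667 | 51 | 13 | 32 |
| Tuesday's | 1.33 | 52 | 26 | 16 |
| Tuesday's | 3.00 | 41 | 47 | 5 |
| Tuesday's | 5.00 | 29 | 64 | 4 |

(scatter of a reading: 1.5 percentage points)

- the numbers in the tables scatter with a standard deviation of 1.5 percentage points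

- which flask leads in share of complex with one exchanged in complex with one exchanged plus complex with two exchanged ("all alike" within 1.5 percentage points) (alder / cedar / oak / maple / all alike)
- share of complex with one exchanged in complex with one exchanged plus complex with two exchanged at the end, alder
- share of complex with one exchanged in complex with one exchanged plus complex with two exchanged at the end, cedar
- share of complex with one exchanged in complex with one exchanged plus complex with two exchanged at the end, oak
- share of complex with one exchanged in complex with one exchanged plus complex with two exchanged at the end, maple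

First, how much ligand does a complex get? I reckoned ligand per complex, 1.10, the charge of incoming ligand divided by the charge of starting complex. That is below 2, so incoming ligand is the limiting reagent for a double exchange, but it is past 1, so some second exchange is paid for.

Second, what share does that buy? In Thursday's run at 0.667 min, complex with one exchanged plus twice complex with two exchanged read 1.02 per complex, near 1.10, and the share read 62.2 %. I took that figure for maple.

Third, does the way in shift it? With 16 % of starting complex left, Tuesday's run at −35 °C read a share of 66.7 %, and Thursday's at −20 °C read 56.0 %, so I put oak, dosed at −50 °C, first, though those two runs also differ in incoming ligand, 0.048 M against 0.031 M.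

The forecast gave 61 % for alder, 63 % for cedar, 68 % for oak and 66 % for maple ("Cold oak gains slightly"), its maple standing above mine.

The flasks gave 49.6 % for alder, 55.4 % for cedar, 61.7 % for oak and 56.1 % for maple, so oak led and alder trailed.

    leaving ligand + incoming ligand ⇌ idle adduct, settled at all times (K = 210 L mol⁻¹, ΔH = 16.0 kJ mol⁻¹)
    starting complex + incoming ligand → leaving ligand + complex with one exchanged (k = 2.65 L mol⁻¹ s⁻¹, Ea = 40.0 kJ mol⁻¹)
    protic impurity + starting complex → quenched substrate (k = 0.640 L mol⁻¹ s⁻¹, Ea = 35.0 kJ mol⁻¹)
    complex with one exchanged + incoming ligand → leaving ligand + complex with two exchanged (k = 1.45 L mol⁻¹ s⁻¹, Ea = 52.0 kJ mol⁻¹)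
    incoming ligand → decomposed reagent (k = 9.83 × 10⁻⁴ s⁻¹, Ea = 83.0 kJ mol⁻¹)
    scavenger + leaving ligand → scavenged by-product (k = 5.91 L mol⁻¹ s⁻¹, Ea = 42.0 kJ mol⁻¹)
    (constants at −20 °C)

Maple fell 6.1 points under my figure. In alder at 3.00 min, complex with one exchanged plus twice complex with two exchanged stood at 0.998 per complex, of the 1.10 charged. Alder's neighbour, with its starting complex cut to 0.0080 M, has 2.75 ligand per complex, past 2, so the charge covers a double exchange. That neighbour ended with a share of 24.2 %, holding 66.4 % of complex with two exchanged and 21.2 % of complex with one exchanged at 3.00 min.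

Readings and results were computed with made-up constants.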